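## Retrosynthetic overview

1. Target 26 ⇐ 5R,6S cis-epoxide 21 by invertive C5–O bond formation with angeloylation of the epoxide oxygen (O6); 21 ⇐ macrocyclic Z-diene 20 by catalyst-controlled epoxidation.
2. 20 ⇐ acyclic triene 19 by ring-closing metathesis at C5=C6 (ten-membered carbocycle, formed second).
3. 19 ⇐ trans-β-vinyl α-methylene lactone 12 by ozonolysis, iodo-Wittig olefination and Stille vinylation (sets the C3=C4 geometry).
4. 12 ⇐ butenolide 6 by anti conjugate vinylation and methylenation; 6 ⇐ alkyne 3 by enantioselective Rh-catalysed C8–O bond formation with acrylic acid, then ring-closing metathesis (γ-lactone, formed first).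
5. 3 ⇐ (S)-citronellyl bromide (supplies C10 with its methyl, C1–C3 and C8–C9) + acetylide.

Locants: C1–C15 are germacrane locants of the target (lactone oxygen on C8, lactone branch on C7, angelate on C6, hydroxyl on C5, ester carbon C15 on C4, methyl C14 on C10).

Assumption: the sense of induction of the two chiral catalysts (steps 2 and 10) is taken by analogy with simple model substrates; if a model run shows the opposite sense, the antipodal ligand is used.

## Route

Step 1
Reactants: 1 (S)-citronellyl bromide [(6S)-8-bromo-2,6-dimethyloct-2-ene]; 2 lithium acetylide ethylenediamine complex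
Product: 3 (5S)-5,9-dimethyldec-8-en-1-yne
Conditions: DMSO, 10 → 25 °C
Reagents that add atoms: none
Why: SN2 alkylation of the acetylide at the primary bromide (alkyne alkylation) adds the two alkyne carbons without touching the C10 stereocentre; the propargylic CH2 is the future C8.

Step 2
Reactants: 3 (5S)-5,9-dimethyldec-8-en-1-yne; 4 acrylic acid
Product: 5 (3R,5S)-5,9-dimethyldeca-1,8-dien-3-yl prop-2-enoate
Conditions: [Rh(cod)Cl]2 (2.5 mol %), (S,S)-Cp-DIOP (6 mol %), ClCH2CH2Cl, 70 °C
Reagents that add atoms: none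
Why: Rhodium-catalysed redox-neutral hydro-acyloxylation of a terminal alkyne: a rhodium hydride isomerises the alkyne to the allene and the acid adds to the π-allyl rhodium at the branched carbon, so the C8–O bond and the 8R centre are set by the chiral diphosphine (catalyst control, the remote C10 centre has no influence).

Step 3
Reactants: 5 (3R,5S)-5,9-dimethyldeca-1,8-dien-3-yl prop-2-enoate
Product: 6 (5R)-5-[(2S)-2,6-dimethylhept-5-en-1-yl]furan-2(5H)-one
Conditions: second-generation Grubbs catalyst (5 mol %), CH2Cl2, 40 °C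
Reagents that add atoms: none
Why: Ring-closing metathesis of the acrylate with the neighbouring vinyl group closes the five-membered lactone with loss of ethene; C8 is not involved and the trisubstituted alkene is too hindered to compete.

Step 4
Reactants: 6 (5R)-5-[(2S)-2,6-dimethylhept-5-en-1-yl]furan-2(5H)-one; 7 vinylmagnesium bromide; 8 N,N-dimethylmethyleneiminium iodide (Eschenmoser's salt)
Product: 10 (3R,4S,5R)-3-[(dimethylamino)methyl]-4-ethenyl-5-[(2S)-2,6-dimethylhept-5-en-1-yl]oxolan-2-one, via bromomagnesium enolate 9 (not isolated)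
Conditions: CuBr·SMe2 (20 mol %), THF, −78 °C; then 8, −78 → 20 °C
Reagents that add atoms: none
Why: Copper-catalysed conjugate addition delivers the vinyl group to the butenolide face anti to the C8 side chain (sets C7, 7,8-trans), and the enolate is trapped in a Mannich reaction anti to the new vinyl group.

Step 5
Reactants: 10 (3R,4S,5R)-3-[(dimethylamino)methyl]-4-ethenyl-5-[(2S)-2,6-dimethylhept-5-en-1-yl]oxolan-2-one
Product: 12 (4S,5R)-4-ethenyl-5-[(2S)-2,6-dimethylhept-5-en-1-yl]-3-methylideneoxolan-2-one, via trimethylammonium iodide 11 (not isolated)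
Conditions: MeI, MeOH, 20 °C; then aq. NaHCO3, EtOAc, 20 °C
Reagents that add atoms: none
Why: N-Methylation followed by E1cB (Hofmann-type) loss of trimethylamine unveils the α-methylene lactone; the mild bicarbonate conditions leave C7 and C8 untouched.

Step 6
Reactants: 12 (4S,5R)-4-ethenyl-5-[(2S)-2,6-dimethylhept-5-en-1-yl]-3-methylideneoxolan-2-one
Product: 14 (4S)-5-[(2R,3S)-3-ethenyl-4-methylidene-5-oxooxolan-2-yl]-4-methylpentanal, via secondary ozonide 13 (not isolated)
Conditions: O3 (1.0 equiv, Sudan Red 7B end point), CH2Cl2, −78 °C; then Me2S, −78 → 20 °C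
Reagents that add atoms: ozone, [O-][O+]=O
Why: Ozonolysis (Criegee mechanism) selects the electron-rich trisubstituted alkene over the monosubstituted vinyl group and the electron-poor methylene lactone, freeing the C3 aldehyde.

Step 7
Reactants: 14 (4S)-5-[(2R,3S)-3-ethenyl-4-methylidene-5-oxooxolan-2-yl]-4-methylpentanal; 15 methyl (triphenylphosphoranylidene)acetate
Product: 17 methyl (2Z,6S)-7-[(2R,3S)-3-ethenyl-4-methylidene-5-oxooxolan-2-yl]-2-iodo-6-methylhept-2-enoate, via iodo ylide 16 (not isolated)
Conditions: 15, N-iodosuccinimide, CH2Cl2, −20 °C; then 14, 20 °C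
Reagents that add atoms: N-iodosuccinimide, O=C1CCC(=O)N1I
Why: Wittig olefination with the stabilised α-iodo ylide places the ester trans to the chain, giving the (Z)-α-iodo enoate that already has the C3=C4 geometry of the target.

Step 8
Reactants: 17 methyl (2Z,6S)-7-[(2R,3S)-3-ethenyl-4-methylidene-5-oxooxolan-2-yl]-2-iodo-6-methylhept-2-enoate; 18 tributyl(vinyl)stannane
Product: 19 methyl (2E,6S)-2-ethenyl-7-[(2R,3S)-3-ethenyl-4-methylidene-5-oxooxolan-2-yl]-6-methylhept-2-enoate
Conditions: Pd2(dba)3 (5 mol %), AsPh3 (20 mol %), CuI (10 mol %), DMF, 25 °C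
Reagents that add atoms: none
Why: Stille coupling replaces iodine by the vinyl group (C5) with retention of the trisubstituted alkene geometry, under neutral conditions that spare the methylene lactone.

Step 9
Reactants: 19 methyl (2E,6S)-2-ethenyl-7-[(2R,3S)-3-ethenyl-4-methylidene-5-oxooxolan-2-yl]-6-methylhept-2-enoate
Product: 20 methyl (3aS,4Z,6E,10S,11aR)-10-methyl-3-methylidene-2-oxo-2,3,3a,8,9,10,11,11a-octahydrocyclodeca[b]furan-6-carboxylate
Conditions: second-generation Hoveyda–Grubbs catalyst (10 mol %), toluene (1 mM), 80 °C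
Reagents that add atoms: none
Why: Ring-closing metathesis of the two terminal vinyl groups forms C5=C6 and the ten-membered carbocycle; the Z-olefin is expected because an E double bond in the conjugated ten-membered diene would be markedly more strained.

Step 10
Reactants: 20 methyl (3aS,4Z,6E,10S,11aR)-10-methyl-3-methylidene-2-oxo-2,3,3a,8,9,10,11,11a-octahydrocyclodeca[b]furan-6-carboxylate
Product: 21 5,6-cis-epoxide of 20 with 5R,6S configuration (7S,8R,10S unchanged)
Conditions: (R,R)-(salen)MnCl [(R,R)-N,N′-bis(3,5-di-tert-butylsalicylidene)cyclohexane-1,2-diaminomanganese chloride] (10 mol %), mCPBA, N-methylmorpholine N-oxide, CH2Cl2, −78 °C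
Reagents that add atoms: meta-chloroperoxybenzoic acid, O=C(OO)c1cccc(Cl)c1
Why: Jacobsen–Katsuki epoxidation selects the cis-disubstituted conjugated C5=C6 bond (the two acrylate-type alkenes are too electron-poor), and the (R,R)-catalyst is expected to give the 5R,6S cis-epoxide by analogy with cis-β-methylstyrene.

Step 11
Reactants: 21 5,6-cis-epoxide (5R,6S); 22 angelic acid [(2Z)-2-methylbut-2-enoic acid]
Product: 26 target CNP0552150.1 [methyl (3aS,4S,5S,6E,10S,11aR)-5-hydroxy-10-methyl-3-methylidene-4-{[(2Z)-2-methylbut-2-enoyl]oxy}-2-oxo-2,3,3a,4,5,8,9,10,11,11a-decahydrocyclodeca[b]furan-6-carboxylate], via angelic trifluoroacetic anhydride 23 (not isolated), via 5-trifluoroacetate 6-alcohol 24 (not isolated), via 5-trifluoroacetate 6-angelate 25 (not isolated)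
Conditions: 22 (3 equiv), (CF3CO)2O (2.5 equiv), CH2Cl2, 0 °C, 30 min; then 21, −40 → 0 °C; then MeOH, Et3N, 0 °C
Reagents that add atoms: trifluoroacetic anhydride, O=C(OC(=O)C(F)(F)F)C(F)(F)F
Why: Proposed new method: one-pot invertive trifluoroacetolysis, mixed-anhydride angeloylation and de-trifluoroacetylation of a vinyl epoxide – angelic acid and the anhydride give mixed anhydride 23 plus one equivalent of CF3CO2H, which opens the protonated epoxide by backside attack of trifluoroacetate at the allylic carbon C5 (inversion, giving 5S; the electron-poor acrylate disfavours a free cation), so the oxygen left on C6 is the epoxide oxygen and the only free hydroxyl, it alone is acylated by 23 (which transfers its non-fluorinated acyl group), and mild methanolysis strips the labile trifluoroacetate from O5, fixing the regiochemistry by mechanism and not by selective acylation of a diol; closest known chemistry: anti ring-opening of epoxides by trifluoroacetic acid and esterification of hindered alcohols through mixed trifluoroacetic anhydrides.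

## Compound list

1 | (S)-citronellyl bromide, (6S)-8-bromo-2,6-dimethyloct-2-ene | CC(C)=CCC[C@H](C)CCBr | starting material
2 | lithium acetylide ethylenediamine complex | [Li+].[C-]#C.NCCN | starting material
3 | (5S)-5,9-dimethyldec-8-en-1-yne | C#CCC[C@@H](C)CCC=C(C)C | intermediate
4 | acrylic acid | C=CC(=O)O | starting material
5 | (3R,5S)-5,9-dimethyldeca-1,8-dien-3-yl prop-2-enoate | C=CC(=O)O[C@@H](C=C)C[C@@H](C)CCC=C(C)C | intermediate
6 | (5R)-5-[(2S)-2,6-dimethylhept-5-en-1-yl]furan-2(5H)-one | O=C1C=C[C@@H](C[C@@H](C)CCC=C(C)C)O1 | intermediate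
7 | vinylmagnesium bromide | C=C[Mg]Br | starting material
8 | N,N-dimethylmethyleneiminium iodide (Eschenmoser's salt) | C=[N+](C)C.[I-] | starting material
9 | bromomagnesium enolate of (5R)-trans-4-ethenyl-5-[(2S)-2,6-dimethylhept-5-en-1-yl]oxolan-2-one | C=C[C@H]1C=C(O[Mg]Br)O[C@@H]1C[C@@H](C)CCC=C(C)C | intermediate
10 | (3R,4S,5R)-3-[(dimethylamino)methyl]-4-ethenyl-5-[(2S)-2,6-dimethylhept-5-en-1-yl]oxolan-2-one | CN(C)C[C@@H]1C(=O)O[C@H](C[C@@H](C)CCC=C(C)C)[C@H]1C=C | intermediate
11 | N-methyl quaternary ammonium iodide of 10 | C[N+](C)(C)C[C@@H]1C(=O)O[C@H](C[C@@H](C)CCC=C(C)C)[C@H]1C=C.[I-] | intermediate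
12 | (4S,5R)-4-ethenyl-5-[(2S)-2,6-dimethylhept-5-en-1-yl]-3-methylideneoxolan-2-one | C=C1C(=O)O[C@H](C[C@@H](C)CCC=C(C)C)[C@H]1C=C | intermediate
13 | secondary ozonide (3,3-dimethyl-1,2,4-trioxolane) of the trisubstituted alkene of 12 | C=C1C(=O)O[C@H](C[C@@H](C)CCC2OOC(C)(C)O2)[C@H]1C=C | intermediate
14 | (4S)-5-[(2R,3S)-3-ethenyl-4-methylidene-5-oxooxolan-2-yl]-4-methylpentanal | C=C1C(=O)O[C@H](C[C@@H](C)CCC=O)[C@H]1C=C | intermediate
15 | methyl (triphenylphosphoranylidene)acetate | COC(=O)C=P(c1ccccc1)(c1ccccc1)c1ccccc1 | starting material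
16 | methyl iodo(triphenylphosphoranylidene)acetate | COC(=O)C(I)=P(c1ccccc1)(c1ccccc1)c1ccccc1 | intermediate
17 | methyl (2Z,6S)-7-[(2R,3S)-3-ethenyl-4-methylidene-5-oxooxolan-2-yl]-2-iodo-6-methylhept-2-enoate | C=C1C(=O)O[C@H](C[C@@H](C)CC/C=C(\I)C(=O)OC)[C@H]1C=C | intermediate
18 | tributyl(vinyl)stannane | C=C[Sn](CCCC)(CCCC)CCCC | starting material
19 | methyl (2E,6S)-2-ethenyl-7-[(2R,3S)-3-ethenyl-4-methylidene-5-oxooxolan-2-yl]-6-methylhept-2-enoate | C=C1C(=O)O[C@H](C[C@@H](C)CC/C=C(\C=C)C(=O)OC)[C@H]1C=C | intermediate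
20 | methyl (3aS,4Z,6E,10S,11aR)-10-methyl-3-methylidene-2-oxo-2,3,3a,8,9,10,11,11a-octahydrocyclodeca[b]furan-6-carboxylate | C=C1C(=O)O[C@@H]2C[C@@H](C)CC/C=C(/C(=O)OC)\C=C/[C@@H]12 | intermediate
21 | 5,6-cis-epoxide of 20, (5R,6S,7S,8R,10S) | C=C1C(=O)O[C@@H]2C[C@@H](C)CC/C=C(/C(=O)OC)[C@H]3O[C@H]3[C@@H]12 | intermediate
22 | angelic acid, (2Z)-2-methylbut-2-enoic acid | C/C=C(/C)C(=O)O | starting material
23 | angelic trifluoroacetic anhydride | C/C=C(/C)C(=O)OC(=O)C(F)(F)F | intermediate
24 | (5S,6S)-6-hydroxy-5-(trifluoroacetoxy) compound (target skeleton, free OH on C6, trifluoroacetate on C5) | C=C1C(=O)O[C@@H]2C[C@@H](C)CC/C=C(/C(=O)OC)[C@H](OC(=O)C(F)(F)F)[C@@H](O)[C@@H]12 | intermediate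
25 | (5S,6S)-6-angeloyloxy-5-(trifluoroacetoxy) compound | C=C1C(=O)O[C@@H]2C[C@@H](C)CC/C=C(/C(=O)OC)[C@H](OC(=O)C(F)(F)F)[C@@H](OC(=O)/C(C)=C\C)[C@@H]12 | intermediate
26 | CNP0552150.1, methyl (3aS,4S,5S,6E,10S,11aR)-5-hydroxy-10-methyl-3-methylidene-4-{[(2Z)-2-methylbut-2-enoyl]oxy}-2-oxo-2,3,3a,4,5,8,9,10,11,11a-decahydrocyclodeca[b]furan-6-carboxylate | C=C1C(=O)O[C@@H]2C[C@@H](C)CC/C=C(/C(=O)OC)[C@H](O)[C@@H](OC(=O)/C(C)=C\C)[C@@H]12 | target

## Step count and risks

Total step count: 11. Longest linear sequence: 11 steps (1 → 26).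

Steps most likely to fail:

Step 11 (proposed new step). Risks are partial loss of inversion at C5, conjugate opening at C3, trifluoroacetylation of O6 (which would give the diol), and acyl migration between O5 and O6. Fallback with known chemistry, setting out from 21: 4-methoxybenzyl alcohol with catalytic BF3·OEt2 in CH2Cl2 at −40 °C opens the epoxide at allylic C5 with inversion to the 5-O-(4-methoxybenzyl) 6-alcohol F3, in which only O6 is free. Yamaguchi esterification (22, 2,4,6-trichlorobenzoyl chloride, Et3N, DMAP, toluene) gives the 5-O-(4-methoxybenzyl) 6-angelate F4. DDQ in CH2Cl2–pH 7 buffer removes the benzyl ether and the route comes back at 26.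

Step 9 (ten-membered ring-closing metathesis). Risks are oligomerisation and formation of the E-olefin. Fallback setting out from 17 (step 8 is then skipped): an intramolecular Heck reaction (Pd(OAc)2, Bu4NCl, K2CO3, DMF, 2 mM, 60 °C) joins C4 to the terminal carbon of the C7 vinyl group, which becomes C5, and β-hydride elimination gives the conjugated macrocycle, expected as the (5E)-isomer of 20 F1. Thiyl-radical equilibration (catalytic PhSSPh, hν, benzene) then converts it into the less strained Z,Z-diene, so the route comes back at 20.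

Step 10 (face selectivity and cis/trans leakage in the epoxidation of the chiral macrocycle). If the ring's own bias overrides the catalyst and the 5S,6R epoxide forms, the fallback sets out from 20: NBS in THF–H2O at 0 °C gives the (5R,6R)-6-bromo-5-hydroxy bromohydrin F2, water opening the bromonium ion at allylic C5 anti to bromine. K2CO3 in acetone closes it to the epoxide whose oxygen lies on the face opposite to the one the electrophile attacked, the complement of direct epoxidation, and the route comes back at 21.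

Further compounds
F1 | step 9 | methyl (3aS,4E,6E,10S,11aR)-10-methyl-3-methylidene-2-oxo-2,3,3a,8,9,10,11,11a-octahydrocyclodeca[b]furan-6-carboxylate, (5E)-isomer of 20 | C=C1C(=O)O[C@@H]2C[C@@H](C)CC/C=C(/C(=O)OC)\C=C\[C@@H]12
F2 | step 10 | (5R,6R)-6-bromo-5-hydroxy bromohydrin of 20 | C=C1C(=O)O[C@@H]2C[C@@H](C)CC/C=C(/C(=O)OC)[C@@H](O)[C@H](Br)[C@@H]12
F3 | step 11 | (5S,6S)-6-hydroxy-5-[(4-methoxybenzyl)oxy] compound | C=C1C(=O)O[C@@H]2C[C@@H](C)CC/C=C(/C(=O)OC)[C@H](OCc3ccc(OC)cc3)[C@@H](O)[C@@H]12
F4 | step 11 | (5S,6S)-6-angeloyloxy-5-[(4-methoxybenzyl)oxy] compound | C=C1C(=O)O[C@@H]2C[C@@H](C)CC/C=C(/C(=O)OC)[C@H](OCc3ccc(OC)cc3)[C@@H](OC(=O)/C(C)=C\C)[C@@H]12
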